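Compare the two charges: the electrophile stands higher than the protonated nucleophile, and a free base of unknown amount has to release that nucleophile.

    electrophile + nucleophile ⇌ acid set free + target (K1 = 0.75, k1 = 3.0 /M/min)
    acid set free + free base ⇌ salt of the base (K2 = 760 /M, k2 = 4.7 /M/min)
    nucleophile + acid set free ⇌ protonated nucleophile, settled at all times (K3 = 2800 /M)
    acid set free + target → side product (k4 = 0.41 /M/min)

electrophile 0.21 M; protonated nucleophile 0.189 M; time 1.0 h

1. the concentration of free base at which the part of the electrophile that has reacted at 1.0 h is just 80%, in M

- Each electrophile used takes one nucleophile, so protonated nucleophile is the limiting reagent. Call the protonated nucleophile charged, divided by the electrophile charged, the supply ceiling 90.0%.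
- The ceiling clears 80%, but that proves little, so count what is left instead of what is made. At 80% you keep 0.0210 M of nucleophile in its forms, 11.1% of the charge, beside 0.0420 M of electrophile.
- First estimate of the base: each electrophile used frees two acids, one from the protonated nucleophile and one from the reaction. Leaving the side product aside, the base must hold 0.336 M as salt.
- Objection: salt gives acid back, so that bill is not yet the need. Some free base must stay to hold the free acid down.
- Better estimate: treat the supply left as protonated and put the first and third equilibria at balance. Free acid is then 0.001186 M, the salt balance asks for 0.373 M of free base beyond the bill, and the total is 0.709 M.
- Objection: this says where the flask can stop, not where it stands after 1.0 h. So I commit to it as my estimate and expect the need to be higher.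
- The forecast gives 0.95 M, with a range of 0.7 M to 1.3 M, on the ground that “the base has to take up about two acid equivalents per electrophile converted”. Its number stands higher than my estimate.
- The simulation gives 1.22 M, higher than the forecast and higher than my estimate. The main reason this flask gets near its ceiling of 90.0% is the capture of acid by free base: with that step taken away, both ways, this flask reaches 8.02% instead of 80.0%. A second flask with half the protonated nucleophile and all other amounts as they are has a ceiling of 45.0%, and it ends its run with 44.8% of the electrophile reacted.

The constants used here were set for the occasion.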